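**Retrosynthetic overview**

- Atom labels (lignan numbering): C7 and C7′ carry the aryl groups, C8 is the hydroxylated ring-fusion carbon, C8′ the ring-fusion CH, C9 and C9′ the ring OCH2 carbons; ring A is made of O, C7′, C8′, C8 and C9, ring B of O, C7, C8, C8′ and C9′.
- The route rests on one feature: C7 (ring B) and C7′ (ring A) are each bonded to a ring oxygen, so both aryl–carbon bonds can be cut back to oxocarbenium ions of the intact cis-fused 3,7-dioxabicyclo[3.3.0]octane, and both aryl groups lie on its convex face. These two bonds are therefore made last, from a bis-lactol diacetate and two equivalents of an arylzinc bromide.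
- Rings A and B form together and earlier, when a dialdehyde loses two benzyl ethers and folds (C9–OH onto C7′, C9′–OH onto C7); no ring is formed in the aryl transfer.
- The six-carbon core comes from but-2-yne-1,4-diol: anti hydroalumination–iodination and methoxycarbonylation fix the alkene geometry, a Sharpless epoxidation sets C8, a copper-catalysed vinyl Grignard opening with inversion sets C8′, and oxidation at C7 plus ozonolysis at C7′ give the dialdehyde.

Key step: step 14

Remark: the lactol and acetate carbons of the bis-lactol and its diacetate are expected as anomeric mixtures; the diacetate is drawn as the exo,exo isomer, and every anomer ionises to the same cations in the key step.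

**Route**

Step 1
Reactants: 1 but-2-yne-1,4-diol
Product: 3 (Z)-2-iodobut-2-ene-1,4-diol, via cyclic alkenylaluminate 2 (not isolated)
Conditions: NaAlH2(OCH2CH2OMe)2, THF, 0 °C to rt; then I2, THF, −78 °C to 0 °C
Reagents that add atoms: iodine, II
Why: Hydroxyl-directed anti hydroalumination of the propargylic alcohol puts hydride and aluminium trans, and iododealumination with retention should give the (Z)-iodoalkene, in which iodine (on the future C8) is cis to the CH2OH group that becomes C9′.

Step 2
Reactants: 3 (Z)-2-iodobut-2-ene-1,4-diol; 4 benzyl bromide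
Product: 5 (Z)-1,4-bis(benzyloxy)-2-iodobut-2-ene
Conditions: NaH (2.5 equiv), 4 (2.4 equiv), Bu4NI (cat.), THF/DMF, 0 °C to rt
Reagents that add atoms: benzyl bromide (the second equivalent of 4), BrCc1ccccc1
Why: Twofold Williamson etherification, one equivalent of benzyl bromide for each primary alkoxide, should leave the alkenyl iodide and its geometry untouched.

Step 3
Reactants: 5 (Z)-1,4-bis(benzyloxy)-2-iodobut-2-ene
Product: 6 methyl (Z)-4-(benzyloxy)-2-[(benzyloxy)methyl]but-2-enoate
Conditions: CO (1 atm), MeOH, Et3N, Pd(PPh3)2Cl2 (5 mol %), DMF, 60 °C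
Reagents that add atoms: carbon monoxide, [C-]#[O+]; methanol, CO
Why: Palladium-catalysed methoxycarbonylation of an alkenyl iodide (oxidative addition, CO insertion, methanolysis) proceeds with retention of alkene geometry, so the new carbon C7 ends up cis to C9′.

Step 4
Reactants: 6 methyl (Z)-4-(benzyloxy)-2-[(benzyloxy)methyl]but-2-enoate
Product: 7 (E)-4-(benzyloxy)-2-[(benzyloxy)methyl]but-2-en-1-ol
Conditions: iBu2AlH (2.5 equiv), CH2Cl2, −78 °C to 0 °C; aq. KNaC4H4O6
Reagents that add atoms: none
Why: 1,2-Reduction of the conjugated ester by the aluminium hydride should give the allylic alcohol (C7–OH) without changing the alkene geometry.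

Step 5
Reactants: 7 (E)-4-(benzyloxy)-2-[(benzyloxy)methyl]but-2-en-1-ol
Product: 8 [(2R,3R)-2,3-bis[(benzyloxy)methyl]oxiran-2-yl]methanol
Conditions: Ti(OiPr)4 (20 mol %), L-(+)-diethyl tartrate (24 mol %), t-BuOOH, 4 Å molecular sieves, CH2Cl2, −20 °C
Reagents that add atoms: tert-butyl hydroperoxide, CC(C)(C)OO
Why: In this Sharpless asymmetric epoxidation the C7 hydroxyl binds titanium and, by the usual facial rule for L-(+)-tartrate, oxygen should be delivered to the face that gives the (2R,3R)-epoxide, which fixes C8 and places the oxygen that becomes the C8 hydroxyl.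

Step 6
Reactants: 8 [(2R,3R)-2,3-bis[(benzyloxy)methyl]oxiran-2-yl]methanol; 9 vinylmagnesium bromide
Product: 10 (2R,3S)-2,3-bis[(benzyloxy)methyl]pent-4-ene-1,2-diol
Conditions: 9 (4 equiv), CuI (0.3 equiv), THF, −40 °C to 0 °C; aq. NH4Cl
Reagents that add atoms: none
Why: Copper-catalysed SN2 opening of the 2,3-epoxy alcohol by the vinyl Grignard reagent should occur at C8′, because C8 is fully substituted, with inversion, which sets C8′ and leaves the C8 oxygen as the tertiary alcohol.

Step 7
Reactants: 10 (2R,3S)-2,3-bis[(benzyloxy)methyl]pent-4-ene-1,2-diol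
Product: 11 (2S,3S)-2,3-bis[(benzyloxy)methyl]-2-hydroxypent-4-enal
Conditions: SO3·pyridine, DMSO, Et3N, CH2Cl2, 0 °C
Reagents that add atoms: none
Why: Parikh–Doering oxidation should convert the primary C7 alcohol of the 1,2-diol into the aldehyde without glycol cleavage or attack on the tertiary alcohol, and C8 has no hydrogen and cannot epimerise.

Step 8
Reactants: 11 (2S,3S)-2,3-bis[(benzyloxy)methyl]-2-hydroxypent-4-enal
Product: 12 (2S,3S)-2,3-bis[(benzyloxy)methyl]-2-[(triethylsilyl)oxy]pent-4-enal
Conditions: Et3SiOTf, 2,6-lutidine, CH2Cl2, −78 °C to 0 °C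
Reagents that add atoms: triethylsilyl trifluoromethanesulfonate, CC[Si](CC)(CC)OS(=O)(=O)C(F)(F)F
Why: Silyl triflate silylation is placed here because the tertiary C8 hydroxyl is the only free OH and the aldehyde, lacking an α-hydrogen, cannot form a silyl enol ether.

Step 9
Reactants: 12 (2S,3S)-2,3-bis[(benzyloxy)methyl]-2-[(triethylsilyl)oxy]pent-4-enal
Product: 14 (2S,3S)-2,3-bis[(benzyloxy)methyl]-2-[(triethylsilyl)oxy]butanedial, via ozonide 13 (not isolated)
Conditions: O3, CH2Cl2, −78 °C; then PPh3, −78 °C to rt
Reagents that add atoms: ozone, [O-][O+]=O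
Why: Ozonolysis of the terminal alkene with reductive work-up unmasks the C7′ aldehyde under neutral conditions, which should avoid epimerisation at C8′ and β-elimination of the C9′ or C8 oxygen.

Step 10
Reactants: 14 (2S,3S)-2,3-bis[(benzyloxy)methyl]-2-[(triethylsilyl)oxy]butanedial
Product: 16 (1S,5S)-1-[(triethylsilyl)oxy]-3,7-dioxabicyclo[3.3.0]octane-2,6-diol, via open-chain dihydroxy dialdehyde 15 (not isolated)
Conditions: H2 (1 atm), Pd/C, EtOAc, rt
Reagents that add atoms: none
Why: Hydrogenolysis of the two benzyl ethers frees the C9 and C9′ hydroxyls, each of which should close a five-membered lactol onto the aldehyde four atoms away (ring A by C9–O to C7′, ring B by C9′–O to C7), and only the cis-fused bicycle dictated by C8 and C8′ can form.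

Step 11
Reactants: 16 (1S,5S)-1-[(triethylsilyl)oxy]-3,7-dioxabicyclo[3.3.0]octane-2,6-diol
Product: 17 (1S,2R,5S,6R)-1-[(triethylsilyl)oxy]-3,7-dioxabicyclo[3.3.0]octane-2,6-diyl diacetate
Conditions: Ac2O, pyridine, DMAP (cat.), CH2Cl2, 0 °C to rt
Reagents that add atoms: acetic anhydride, CC(=O)OC(C)=O
Why: Acylation of the two lactol hydroxyls, the only free OH groups, should give the anomeric diacetate.

Step 12
Reactants: 18 4-bromo-2,6-dimethoxyphenol; 4 benzyl bromide
Product: 19 2-(benzyloxy)-5-bromo-1,3-dimethoxybenzene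
Conditions: K2CO3, DMF, 60 °C
Reagents that add atoms: none
Why: Williamson etherification of the phenoxide should protect the phenol as a benzyl ether that tolerates the organometallic steps.

Step 13
Reactants: 19 2-(benzyloxy)-5-bromo-1,3-dimethoxybenzene
Product: 21 [4-(benzyloxy)-3,5-dimethoxyphenyl]zinc bromide, via arylmagnesium bromide 20 (not isolated)
Conditions: Mg turnings, LiCl, THF, rt; then ZnBr2, THF, 0 °C to rt
Reagents that add atoms: zinc bromide, Br[Zn]Br
Why: Magnesium insertion into the aryl bromide followed by transmetalation to zinc should give an aryl donor whose carbon–metal bond fixes attachment para to the benzyloxy group.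

Step 14
Reactants: 17 (1S,2R,5S,6R)-1-[(triethylsilyl)oxy]-3,7-dioxabicyclo[3.3.0]octane-2,6-diyl diacetate; 21 [4-(benzyloxy)-3,5-dimethoxyphenyl]zinc bromide
Product: 23 4,4′-di-O-benzyl-8-O-(triethylsilyl)-8-hydroxysyringaresinol, via C7′-aryl monoacetate 22 (not isolated)
Conditions: 21 (3 equiv, THF exchanged for toluene), BF3·OEt2 (3 equiv), CH2Cl2/toluene, −78 °C to −20 °C
Reagents that add atoms: [4-(benzyloxy)-3,5-dimethoxyphenyl]zinc bromide (the second equivalent of 21), COc1cc([Zn]Br)cc(OC)c1OCc1ccccc1
Why: BF3·OEt2 should ionise first the C7′ acetate and then the C7 acetate (the latter slowed by the adjacent C8 oxygen) to oxocarbenium ions stabilised by the ring oxygens, and each ion is captured by aryl transfer from one equivalent of the arylzinc bromide, forming the C7′–aryl and C7–aryl bonds. The closest known reaction type is the Lewis acid-promoted C-arylation of furanosyl acetates and halides with arylzinc reagents, used here twice on one bis-acetal. No ring is closed in this step, since rings A and B are already in place. C7′ is set by attack on the convex face of the cis-fused bicycle, the concave face being covered by ring B, and C7 is set in the same way with ring A covering the other face, which is also the inside attack cis to the C8 oxygen that five-membered oxocarbenium ions favour. The step needs exo delivery at both carbons and para attachment on the arene: the first is secured by the cup shape fixed by C8 and C8′ together with a C8 silyl ether that cannot bridge to C7 (an ester there would send the aryl group to the concave face), the second by the carbon–zinc bond.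

Step 15
Reactants: 23 4,4′-di-O-benzyl-8-O-(triethylsilyl)-8-hydroxysyringaresinol
Product: 24 4,4′-di-O-benzyl-8-hydroxysyringaresinol
Conditions: Bu4NF, THF, 0 °C to rt
Reagents that add atoms: none
Why: Fluoride-induced cleavage of the tertiary silyl ether under basic conditions should avoid acid-promoted epimerisation at the benzylic carbons C7 and C7′.

Step 16
Reactants: 24 4,4′-di-O-benzyl-8-hydroxysyringaresinol
Product: 25 8-hydroxysyringaresinol
Conditions: H2 (1 atm), Pd/C, EtOAc, rt
Reagents that add atoms: none
Why: Hydrogenolysis of the two aryl benzyl ethers, which cleave much faster than the benzylic C7–O and C7′–O ring bonds, should free both phenols and give the target.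

**Compound list**

1 | but-2-yne-1,4-diol | OCC#CCO | starting material
2 | cyclic sodium alkenylaluminate from hydroalumination of 1 (simplified formula; Al on the future C8, chelated by the C9′ alkoxide) | [Na+].[Na+].[O-]CC1=CCO[Al-]1(OCCOC)OCCOC | intermediate (not isolated)
3 | (Z)-2-iodobut-2-ene-1,4-diol | OC/C=C(\I)CO | intermediate
4 | benzyl bromide | BrCc1ccccc1 | starting material
5 | (Z)-1,4-bis(benzyloxy)-2-iodobut-2-ene | c1ccccc1COC/C=C(\I)COCc1ccccc1 | intermediate
6 | methyl (Z)-4-(benzyloxy)-2-[(benzyloxy)methyl]but-2-enoate | COC(=O)/C(COCc1ccccc1)=C\COCc1ccccc1 | intermediate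
7 | (E)-4-(benzyloxy)-2-[(benzyloxy)methyl]but-2-en-1-ol | OC/C(COCc1ccccc1)=C\COCc1ccccc1 | intermediate
8 | [(2R,3R)-2,3-bis[(benzyloxy)methyl]oxiran-2-yl]methanol | OC[C@]1(COCc2ccccc2)O[C@@H]1COCc1ccccc1 | intermediate
9 | vinylmagnesium bromide | C=C[Mg]Br | starting material
10 | (2R,3S)-2,3-bis[(benzyloxy)methyl]pent-4-ene-1,2-diol | OC[C@@](O)(COCc1ccccc1)[C@@H](C=C)COCc1ccccc1 | intermediate
11 | (2S,3S)-2,3-bis[(benzyloxy)methyl]-2-hydroxypent-4-enal | O=C[C@@](O)(COCc1ccccc1)[C@@H](C=C)COCc1ccccc1 | intermediate
12 | (2S,3S)-2,3-bis[(benzyloxy)methyl]-2-[(triethylsilyl)oxy]pent-4-enal | O=C[C@@](O[Si](CC)(CC)CC)(COCc1ccccc1)[C@@H](C=C)COCc1ccccc1 | intermediate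
13 | ozonide (1,2,4-trioxolane) of 12, mixture at the trioxolane carbon | O=C[C@@](O[Si](CC)(CC)CC)(COCc1ccccc1)[C@@H](C1OCOO1)COCc1ccccc1 | intermediate (not isolated)
14 | (2S,3S)-2,3-bis[(benzyloxy)methyl]-2-[(triethylsilyl)oxy]butanedial | O=C[C@@](O[Si](CC)(CC)CC)(COCc1ccccc1)[C@@H](C=O)COCc1ccccc1 | intermediate
15 | (2S,3S)-2,3-bis(hydroxymethyl)-2-[(triethylsilyl)oxy]butanedial (open-chain form) | O=C[C@@](O[Si](CC)(CC)CC)(CO)[C@@H](C=O)CO | intermediate (not isolated)
16 | (1S,5S)-1-[(triethylsilyl)oxy]-3,7-dioxabicyclo[3.3.0]octane-2,6-diol, cis-fused bis-lactol, anomeric mixture at C2 and C6 | OC1OC[C@]2(O[Si](CC)(CC)CC)C(O)OC[C@H]12 | intermediate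
17 | (1S,2R,5S,6R)-1-[(triethylsilyl)oxy]-3,7-dioxabicyclo[3.3.0]octane-2,6-diyl diacetate (exo,exo-diacetate; C1 = C8, C2 = C7, C5 = C8′, C6 = C7′) | CC(=O)O[C@H]1OC[C@]2(O[Si](CC)(CC)CC)[C@@H](OC(C)=O)OC[C@H]12 | intermediate
18 | 4-bromo-2,6-dimethoxyphenol | COc1cc(Br)cc(OC)c1O | starting material
19 | 2-(benzyloxy)-5-bromo-1,3-dimethoxybenzene | COc1cc(Br)cc(OC)c1OCc1ccccc1 | intermediate
20 | [4-(benzyloxy)-3,5-dimethoxyphenyl]magnesium bromide | COc1cc([Mg]Br)cc(OC)c1OCc1ccccc1 | intermediate (not isolated)
21 | [4-(benzyloxy)-3,5-dimethoxyphenyl]zinc bromide | COc1cc([Zn]Br)cc(OC)c1OCc1ccccc1 | intermediate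
22 | C7′-aryl C7-acetate: (1S,2R,5R,6S)-6-[4-(benzyloxy)-3,5-dimethoxyphenyl]-1-[(triethylsilyl)oxy]-3,7-dioxabicyclo[3.3.0]octan-2-yl acetate | COc1cc([C@H]2OC[C@]3(O[Si](CC)(CC)CC)[C@@H](OC(C)=O)OC[C@H]23)cc(OC)c1OCc1ccccc1 | intermediate (not isolated)
23 | (7R,7′S,8S,8′R)-4,4′-di-O-benzyl-8-O-(triethylsilyl)-8-hydroxysyringaresinol | COc1cc([C@H]2OC[C@]3(O[Si](CC)(CC)CC)[C@@H](c4cc(OC)c(OCc5ccccc5)c(OC)c4)OC[C@H]23)cc(OC)c1OCc1ccccc1 | intermediate
24 | (7R,7′S,8S,8′R)-4,4′-di-O-benzyl-8-hydroxysyringaresinol | COc1cc([C@H]2OC[C@]3(O)[C@@H](c4cc(OC)c(OCc5ccccc5)c(OC)c4)OC[C@H]23)cc(OC)c1OCc1ccccc1 | intermediate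
25 | (7R,7′S,8S,8′R)-8-hydroxysyringaresinol | COc1cc([C@H]2OC[C@]3(O)[C@@H](c4cc(OC)c(O)c(OC)c4)OC[C@H]23)cc(OC)c1O | target

**Step count**

Total step count: 16. Longest linear sequence: 14 steps (steps 1 to 11, then 14 to 16).

**Steps most likely to fail**

Step 14. Aryl transfer from zinc may be too slow to compete with breakdown of the oxocarbenium ions (elimination toward the enol ether at C7′, loss of the silyl ether), or facial control at C7 may erode next to the silyloxy group. The fallback sets out from bis-lactol 16 and arylmagnesium bromide 20 and avoids oxocarbenium arylation. Excess 20 in THF at 0 °C should add to the open-chain aldehyde forms of 16 to give (2S,3R)-1,4-bis[4-(benzyloxy)-3,5-dimethoxyphenyl]-2,3-bis(hydroxymethyl)-2-[(triethylsilyl)oxy]butane-1,4-diol F1, a mixture at the two benzylic carbinol carbons. Camphorsulfonic acid in CH2Cl2 at 0 °C should then ionise the two electron-rich benzylic alcohols; the C9′ hydroxyl closes ring B onto C7 and the C9 hydroxyl closes ring A onto C7′. Because the benzylic ionisation is reversible, both aryl groups should settle on the convex face. The route is rejoined at 23.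

Step 6. Bromide may open the epoxide in place of the vinyl group, or attack at C8′ may be slow because this carbon is flanked by a benzyloxymethyl group. The fallback sets out from 8 and uses aluminium-directed delivery of an alkyne. Et2AlC≡CSiMe3 (from Me3SiC≡CLi and Et2AlCl) in toluene at 0 °C should be delivered from the aluminium alkoxide of the C7 hydroxyl to C8′ with inversion, giving (2R,3S)-2,3-bis[(benzyloxy)methyl]-5-(trimethylsilyl)pent-4-yne-1,2-diol F2. K2CO3 in MeOH removes the silyl group to give (2R,3S)-2,3-bis[(benzyloxy)methyl]pent-4-yne-1,2-diol F3. Semihydrogenation (H2, Pd/CaCO3 poisoned with Pb(OAc)2, quinoline) returns to the route at 10.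

Step 5. Turnover may be slow and enantiofacial control incomplete, because the benzyloxymethyl group on C8′ is cis to the directing CH2OH group. The fallback sets out from 7 and replaces hydroxyl-directed titanium catalysis by a Shi epoxidation: D-fructose-derived ketone catalyst, KHSO5 (as 2KHSO5·KHSO4·K2SO4), K2CO3, MeCN/dimethoxymethane/water, 0 °C. Here the face is chosen by the dioxirane from the substitution pattern of the alkene, not by the hydroxyl. By analogy with trans-disubstituted and trisubstituted alkenes (the C9 and C9′ groups are the trans pair), this catalyst enantiomer is expected to give the same (2R,3R)-epoxide. The route is rejoined directly at 8 and no new compound arises (F0).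

**Further compounds**

F1 | step 14 | (2S,3R)-1,4-bis[4-(benzyloxy)-3,5-dimethoxyphenyl]-2,3-bis(hydroxymethyl)-2-[(triethylsilyl)oxy]butane-1,4-diol (mixture at C1 and C4) | COc1cc(C(O)[C@@](O[Si](CC)(CC)CC)(CO)[C@H](CO)C(O)c2cc(OC)c(OCc3ccccc3)c(OC)c2)cc(OC)c1OCc1ccccc1
F2 | step 6 | (2R,3S)-2,3-bis[(benzyloxy)methyl]-5-(trimethylsilyl)pent-4-yne-1,2-diol | OC[C@@](O)(COCc1ccccc1)[C@@H](C#C[Si](C)(C)C)COCc1ccccc1
F3 | step 6 | (2R,3S)-2,3-bis[(benzyloxy)methyl]pent-4-yne-1,2-diol | OC[C@@](O)(COCc1ccccc1)[C@@H](C#C)COCc1ccccc1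
F0 | step 5 | none | none
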